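**Plan**

- Retrosynthesis: cut C6=C7 (cross-metathesis with a vinyl lactone), re-form the C7–O bond of a 2-(iodomethyl)tetrahydropyran (reverse of a zinc fragmentation), cut C13–C14 (styryl addition to an aldehyde), then cut C10–C11, O–C11 and C9–O of that ring (Prins cyclisation).
- Feature used: the 9,11-anti diol next to C6=C7 maps onto an all-cis 2,4,6-trisubstituted tetrahydropyran (ring O bridging C7 and C11, hydroxyl on C9) whose C7–O bond is later eliminated to give the alkene.
- Forward: epoxide opening gives the C7 carbinol; the Prins reaction closes the tetrahydropyran (O, C7–C11); the styryl group is added at C13; zinc opens the ring to the acyclic chain; the lactone ring, made separately by acrylate ring-closing metathesis, is joined last.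
- Stereochemistry: C7 from (S)-glycidyl tosylate sets C9 and C11 through the all-equatorial Prins chair and is then erased; C13 comes from a (−)-MIB-catalysed alkenylzinc addition; lactone C5 comes from (R)-epichlorohydrin.
- Alkene geometry: C14=C15 from syn-hydroboration of phenylacetylene; C6=C7 from thermodynamically controlled cross-metathesis.

Key step: step 3

Remark on numbering: atoms follow the target chain (C1 lactone C=O, C5 lactone CH–O, C6=C7, carbinols C9/C11/C13, C14=C15–Ph; target = 5R,9S,11R,13R). The carbon called C6 in compounds 3–17 (CH2OTs → CH2I → =CH2) leaves as ethylene in step 15 and is replaced by the vinyl CH of 24.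

**Route**

Step 1
Reactants: 1 (2S)-oxiran-2-ylmethyl 4-methylbenzenesulfonate [(S)-glycidyl tosylate]; 2 vinylmagnesium bromide
Product: 3 (2S)-2-hydroxypent-4-en-1-yl 4-methylbenzenesulfonate
Conditions: CuI (10 mol %), THF, −40 °C; aq NH4Cl
Reagents that add atoms: none
Why: CuI-catalysed Grignard opening of a terminal epoxide (organocuprate SN2 attack at the unsubstituted epoxide carbon) is faster than sulfonate displacement at low temperature and does not touch the C–O bond of the stereocentre, so the S configuration is carried into 3.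

Step 2
Reactants: 4 3-(benzyloxy)propan-1-ol
Product: 5 3-(benzyloxy)propanal
Conditions: IBX, EtOAc, 75 °C
Reagents that add atoms: none
Why: IBX oxidation of a primary alcohol stops at the aldehyde and needs no base, which avoids β-elimination of benzyl alcohol from 5.

Step 3
Reactants: 3 (2S)-2-hydroxypent-4-en-1-yl 4-methylbenzenesulfonate; 5 3-(benzyloxy)propanal
Product: 7 [(2S,4R,6S)-6-[2-(benzyloxy)ethyl]-4-hydroxyoxan-2-yl]methyl 4-methylbenzenesulfonate (all-cis tetrahydropyranol), via C9 trifluoroacetate ester 6 (not isolated)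
Conditions: CF3CO2H, CH2Cl2, 0 °C → rt; then K2CO3, MeOH, 0 °C
Reagents that add atoms: trifluoroacetic acid, OC(=O)C(F)(F)F (its oxygen becomes the C9 hydroxyl oxygen)
Why: Prins cyclisation: 3 and 5 form a hemiacetal that ionises to an (E)-oxocarbenium ion (C7–O+=C11), the terminal alkene carbon C10 attacks C11, and the secondary cation at C9 is captured by trifluoroacetate to give 6, which brief methanolysis converts into 7. The closest known reaction is the trifluoroacetic acid-promoted condensation of homoallylic alcohols with aliphatic aldehydes to all-cis 2,6-disubstituted tetrahydropyran-4-ols. The one ring formed (O, C7–C11) closes in a cationic 6-endo mode, both alkene carbons becoming ring members, through a chair transition state. C11 is controlled by the existing C7 centre because the tosyloxymethyl group and the benzyloxyethyl chain both sit equatorial in that chair, and C9 is controlled by equatorial capture of the cation, so 7 should be the 2,4,6-all-cis isomer (7S,9R,11S). The step needs high cis selectivity and no loss of optical purity at C7; the chair preference of the (E)-oxocarbenium ion secures the first, and the absence of cation-stabilising aryl groups on either partner, which keeps 2-oxonia-Cope exchange slow, secures the second. The benzyl ether and the primary tosylate are inert to trifluoroacetic acid, and cold K2CO3/MeOH should cleave only the trifluoroacetate.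

Step 4
Reactants: 7 [(2S,4R,6S)-6-[2-(benzyloxy)ethyl]-4-hydroxyoxan-2-yl]methyl 4-methylbenzenesulfonate
Product: 8 [(2S,4R,6S)-6-[2-(benzyloxy)ethyl]-4-[(tert-butyldimethylsilyl)oxy]oxan-2-yl]methyl 4-methylbenzenesulfonate
Conditions: TBSCl, imidazole, DMF, rt
Reagents that add atoms: tert-butyldimethylsilyl chloride (TBSCl), CC(C)(C)[Si](C)(C)Cl
Why: Standard silylation of an unhindered equatorial secondary alcohol, which leaves the tosylate, the benzyl ether and all stereocentres untouched.

Step 5
Reactants: 8 [(2S,4R,6S)-6-[2-(benzyloxy)ethyl]-4-[(tert-butyldimethylsilyl)oxy]oxan-2-yl]methyl 4-methylbenzenesulfonate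
Product: 9 [(2S,4R,6S)-4-[(tert-butyldimethylsilyl)oxy]-6-(2-hydroxyethyl)oxan-2-yl]methyl 4-methylbenzenesulfonate
Conditions: H2 (1 atm), Pd/C, EtOAc, rt
Reagents that add atoms: none
Why: Hydrogenolysis of a benzyl ether over Pd/C, run in ethyl acetate so that the silyl ether and the alkyl tosylate should survive, at a stage where no alkene is yet present.

Step 6
Reactants: 9 [(2S,4R,6S)-4-[(tert-butyldimethylsilyl)oxy]-6-(2-hydroxyethyl)oxan-2-yl]methyl 4-methylbenzenesulfonate
Product: 10 [(2S,4R,6R)-4-[(tert-butyldimethylsilyl)oxy]-6-(2-oxoethyl)oxan-2-yl]methyl 4-methylbenzenesulfonate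
Conditions: IBX, EtOAc, 75 °C
Reagents that add atoms: none
Why: IBX oxidation of the primary alcohol under neutral conditions, chosen because a base could open the ring of this β-alkoxy aldehyde by retro-oxa-Michael elimination (the descriptor at C11 changes by priority only).

Step 7
Reactants: 10 [(2S,4R,6R)-4-[(tert-butyldimethylsilyl)oxy]-6-(2-oxoethyl)oxan-2-yl]methyl 4-methylbenzenesulfonate; 11 phenylacetylene
Product: 14 [(2S,4R,6S)-4-[(tert-butyldimethylsilyl)oxy]-6-[(2R,3E)-2-hydroxy-4-phenylbut-3-en-1-yl]oxan-2-yl]methyl 4-methylbenzenesulfonate, via dicyclohexyl[(E)-2-phenylethenyl]borane 12 (not isolated), via methyl[(E)-2-phenylethenyl]zinc 13 (not isolated)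
Conditions: 11, Cy2BH, toluene, 0 °C → rt; Me2Zn, −78 °C; (−)-MIB [(2S)-3-exo-morpholinoisoborneol] (5 mol %), then 10, −10 °C; aq NH4Cl
Reagents that add atoms: none
Why: Catalytic asymmetric alkenylzinc addition: syn-hydroboration of 11 gives the (E)-alkenylborane 12, boron-to-zinc exchange gives 13, and the (−)-MIB–zinc complex should deliver the styryl group to the Si face of the aldehyde (the sense this ligand shows in dialkylzinc additions), setting C13 as R under catalyst control with the E geometry fixed by the hydroboration, while the tosylate is inert to organozinc species at this temperature.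

Step 8
Reactants: 14 [(2S,4R,6S)-4-[(tert-butyldimethylsilyl)oxy]-6-[(2R,3E)-2-hydroxy-4-phenylbut-3-en-1-yl]oxan-2-yl]methyl 4-methylbenzenesulfonate
Product: 15 [(2S,4R,6R)-4-[(tert-butyldimethylsilyl)oxy]-6-[(2R,3E)-2-[(tert-butyldimethylsilyl)oxy]-4-phenylbut-3-en-1-yl]oxan-2-yl]methyl 4-methylbenzenesulfonate
Conditions: TBSCl, imidazole, DMAP (cat.), DMF, rt
Reagents that add atoms: tert-butyldimethylsilyl chloride (TBSCl), CC(C)(C)[Si](C)(C)Cl
Why: Silylation of the allylic secondary alcohol, which protects C13–OH and makes the styryl alkene a hindered, poor metathesis partner for step 15.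

Step 9
Reactants: 15 [(2S,4R,6R)-4-[(tert-butyldimethylsilyl)oxy]-6-[(2R,3E)-2-[(tert-butyldimethylsilyl)oxy]-4-phenylbut-3-en-1-yl]oxan-2-yl]methyl 4-methylbenzenesulfonate
Product: 16 (2S,4R,6R)-2-(iodomethyl)-4-[(tert-butyldimethylsilyl)oxy]-6-[(2R,3E)-2-[(tert-butyldimethylsilyl)oxy]-4-phenylbut-3-en-1-yl]oxane
Conditions: NaI, acetone, reflux
Reagents that add atoms: sodium iodide, [Na+].[I-]
Why: Finkelstein SN2 displacement of the primary tosylate by iodide, to which the silyl ethers and the alkene are inert.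

Step 10
Reactants: 16 (2S,4R,6R)-2-(iodomethyl)-4-[(tert-butyldimethylsilyl)oxy]-6-[(2R,3E)-2-[(tert-butyldimethylsilyl)oxy]-4-phenylbut-3-en-1-yl]oxane
Product: 17 (1E,3R,5R,7S)-3,7-bis[(tert-butyldimethylsilyl)oxy]-1-phenyldeca-1,9-dien-5-ol
Conditions: Zn dust (activated), EtOH, reflux; aq NH4Cl
Reagents that add atoms: none
Why: Vasella-type reductive fragmentation: zinc inserts into the C–I bond and the β-alkoxy organozinc eliminates, cleaving C7–O to give the terminal alkene and releasing the ring oxygen as the C11 hydroxyl, so that C7 is erased and the untouched cis C9/C11 ring relationship becomes the 9,11-anti diol pattern.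

Step 11
Reactants: 18 (2R)-2-(chloromethyl)oxirane [(R)-epichlorohydrin]; 2 vinylmagnesium bromide
Product: 19 (2R)-1-chloropent-4-en-2-ol
Conditions: CuI (10 mol %), THF, −40 °C; aq NH4Cl
Reagents that add atoms: none
Why: The same CuI-catalysed epoxide opening as in step 1, with attack at the epoxide CH2 so that the stereocentre is untouched and the chloride is not displaced at low temperature.

Step 12
Reactants: 19 (2R)-1-chloropent-4-en-2-ol
Product: 21 (3R)-hexa-1,5-dien-3-ol, via (2R)-2-allyloxirane 20 (not isolated)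
Conditions: Me3S+ I− (3.5 equiv), n-BuLi (3.4 equiv), THF, −20 °C → rt
Reagents that add atoms: trimethylsulfonium iodide, C[S+](C)C.[I-] (delivers the terminal CH2 of the new vinyl group)
Why: Known one-carbon homologation of epoxides to allylic alcohols with excess dimethylsulfonium methylide: the ylide closes the chlorohydrin to epoxide 20, opens it at the terminal carbon, and the β-alkoxy sulfonium salt is deprotonated to an ylide that eliminates dimethyl sulfide, all without touching the stereocentre.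

Step 13
Reactants: 21 (3R)-hexa-1,5-dien-3-ol; 22 acryloyl chloride
Product: 23 (3R)-hexa-1,5-dien-3-yl prop-2-enoate
Conditions: Et3N, DMAP (cat.), CH2Cl2, 0 °C
Reagents that add atoms: none
Why: Acylation of a secondary alcohol with an acid chloride, with retention at the carbinol carbon.

Step 14
Reactants: 23 (3R)-hexa-1,5-dien-3-yl prop-2-enoate
Product: 24 (6R)-6-ethenyl-5,6-dihydro-2H-pyran-2-one
Conditions: first-generation Grubbs catalyst RuCl2(PCy3)2(=CHPh) (5 mol %), CH2Cl2 (high dilution), 40 °C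
Reagents that add atoms: none
Why: Ring-closing metathesis in which the ruthenium carbene loads on the unhindered allyl terminus and closes onto the acrylate, giving the six-membered unsaturated lactone in preference to the butenolide that would need the hindered vinyl carbinol alkene.

Step 15
Reactants: 17 (1E,3R,5R,7S)-3,7-bis[(tert-butyldimethylsilyl)oxy]-1-phenyldeca-1,9-dien-5-ol; 24 (6R)-6-ethenyl-5,6-dihydro-2H-pyran-2-one
Product: 25 (6R)-6-[(1E,4S,6R,8R,9E)-4,8-bis[(tert-butyldimethylsilyl)oxy]-6-hydroxy-10-phenyldeca-1,9-dien-1-yl]-5,6-dihydro-2H-pyran-2-one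
Conditions: 24 (3 equiv), second-generation Grubbs catalyst RuCl2(PCy3)(H2IMes)(=CHPh) (5–10 mol %), CH2Cl2, 40 °C
Reagents that add atoms: none
Why: Olefin cross-metathesis between an unhindered terminal alkene and a slowly homodimerising, allylically oxygenated vinyl partner used in excess, which should give the E alkene under thermodynamic control while the silyloxy-flanked 1,2-disubstituted styryl alkene reacts much more slowly and no stereocentre is affected.

Step 16
Reactants: 25 (6R)-6-[(1E,4S,6R,8R,9E)-4,8-bis[(tert-butyldimethylsilyl)oxy]-6-hydroxy-10-phenyldeca-1,9-dien-1-yl]-5,6-dihydro-2H-pyran-2-one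
Product: 26 (6R)-6-[(1E,4S,6R,8R,9E)-4,6,8-trihydroxy-10-phenyldeca-1,9-dien-1-yl]-5,6-dihydro-2H-pyran-2-one (target)
Conditions: HF·pyridine, pyridine, THF, 0 °C → rt
Reagents that add atoms: none
Why: Fluoride-mediated cleavage of both silyl ethers under buffered conditions that spare the unsaturated lactone and should not ionise the cinnamyl-type C13 alcohol.

**Compound list**

1 | (2S)-oxiran-2-ylmethyl 4-methylbenzenesulfonate | Cc1ccc(cc1)S(=O)(=O)OC[C@@H]1CO1 | starting material
2 | vinylmagnesium bromide | C=C[Mg]Br | starting material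
3 | (2S)-2-hydroxypent-4-en-1-yl 4-methylbenzenesulfonate | Cc1ccc(cc1)S(=O)(=O)OC[C@@H](O)CC=C | intermediate
4 | 3-(benzyloxy)propan-1-ol | OCCCOCc1ccccc1 | starting material
5 | 3-(benzyloxy)propanal | O=CCCOCc1ccccc1 | intermediate
6 | (2S,4R,6S)-2-[2-(benzyloxy)ethyl]-6-[(tosyloxy)methyl]oxan-4-yl trifluoroacetate (all-cis) | Cc1ccc(cc1)S(=O)(=O)OC[C@@H]1C[C@H](OC(=O)C(F)(F)F)C[C@H](CCOCc2ccccc2)O1 | intermediate
7 | [(2S,4R,6S)-6-[2-(benzyloxy)ethyl]-4-hydroxyoxan-2-yl]methyl 4-methylbenzenesulfonate (all-cis) | Cc1ccc(cc1)S(=O)(=O)OC[C@@H]1C[C@H](O)C[C@H](CCOCc2ccccc2)O1 | intermediate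
8 | [(2S,4R,6S)-6-[2-(benzyloxy)ethyl]-4-[(tert-butyldimethylsilyl)oxy]oxan-2-yl]methyl 4-methylbenzenesulfonate | Cc1ccc(cc1)S(=O)(=O)OC[C@@H]1C[C@H](O[Si](C)(C)C(C)(C)C)C[C@H](CCOCc2ccccc2)O1 | intermediate
9 | [(2S,4R,6S)-4-[(tert-butyldimethylsilyl)oxy]-6-(2-hydroxyethyl)oxan-2-yl]methyl 4-methylbenzenesulfonate | Cc1ccc(cc1)S(=O)(=O)OC[C@@H]1C[C@H](O[Si](C)(C)C(C)(C)C)C[C@H](CCO)O1 | intermediate
10 | [(2S,4R,6R)-4-[(tert-butyldimethylsilyl)oxy]-6-(2-oxoethyl)oxan-2-yl]methyl 4-methylbenzenesulfonate | Cc1ccc(cc1)S(=O)(=O)OC[C@@H]1C[C@H](O[Si](C)(C)C(C)(C)C)C[C@H](CC=O)O1 | intermediate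
11 | phenylacetylene | C#Cc1ccccc1 | starting material
12 | dicyclohexyl[(E)-2-phenylethenyl]borane | C1CCC(CC1)B(/C=C/c1ccccc1)C1CCCCC1 | intermediate
13 | methyl[(E)-2-phenylethenyl]zinc | C[Zn]/C=C/c1ccccc1 | intermediate
14 | [(2S,4R,6S)-4-[(tert-butyldimethylsilyl)oxy]-6-[(2R,3E)-2-hydroxy-4-phenylbut-3-en-1-yl]oxan-2-yl]methyl 4-methylbenzenesulfonate | Cc1ccc(cc1)S(=O)(=O)OC[C@@H]1C[C@H](O[Si](C)(C)C(C)(C)C)C[C@H](C[C@@H](O)/C=C/c2ccccc2)O1 | intermediate
15 | [(2S,4R,6R)-4-[(tert-butyldimethylsilyl)oxy]-6-[(2R,3E)-2-[(tert-butyldimethylsilyl)oxy]-4-phenylbut-3-en-1-yl]oxan-2-yl]methyl 4-methylbenzenesulfonate | Cc1ccc(cc1)S(=O)(=O)OC[C@@H]1C[C@H](O[Si](C)(C)C(C)(C)C)C[C@H](C[C@@H](O[Si](C)(C)C(C)(C)C)/C=C/c2ccccc2)O1 | intermediate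
16 | (2S,4R,6R)-2-(iodomethyl)-4-[(tert-butyldimethylsilyl)oxy]-6-[(2R,3E)-2-[(tert-butyldimethylsilyl)oxy]-4-phenylbut-3-en-1-yl]oxane | IC[C@@H]1C[C@H](O[Si](C)(C)C(C)(C)C)C[C@H](C[C@@H](O[Si](C)(C)C(C)(C)C)/C=C/c2ccccc2)O1 | intermediate
17 | (1E,3R,5R,7S)-3,7-bis[(tert-butyldimethylsilyl)oxy]-1-phenyldeca-1,9-dien-5-ol | C=CC[C@H](O[Si](C)(C)C(C)(C)C)C[C@@H](O)C[C@@H](O[Si](C)(C)C(C)(C)C)/C=C/c1ccccc1 | intermediate
18 | (2R)-2-(chloromethyl)oxirane | ClC[C@H]1CO1 | starting material
19 | (2R)-1-chloropent-4-en-2-ol | ClC[C@H](O)CC=C | intermediate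
20 | (2R)-2-(prop-2-en-1-yl)oxirane | C=CC[C@@H]1CO1 | intermediate
21 | (3R)-hexa-1,5-dien-3-ol | C=C[C@H](O)CC=C | intermediate
22 | acryloyl chloride | C=CC(=O)Cl | starting material
23 | (3R)-hexa-1,5-dien-3-yl prop-2-enoate | C=CC(=O)O[C@@H](C=C)CC=C | intermediate
24 | (6R)-6-ethenyl-5,6-dihydro-2H-pyran-2-one | O=C1C=CC[C@H](C=C)O1 | intermediate
25 | (6R)-6-[(1E,4S,6R,8R,9E)-4,8-bis[(tert-butyldimethylsilyl)oxy]-6-hydroxy-10-phenyldeca-1,9-dien-1-yl]-5,6-dihydro-2H-pyran-2-one | O=C1C=CC[C@H](/C=C/C[C@H](O[Si](C)(C)C(C)(C)C)C[C@@H](O)C[C@@H](O[Si](C)(C)C(C)(C)C)/C=C/c2ccccc2)O1 | intermediate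
26 | (6R)-6-[(1E,4S,6R,8R,9E)-4,6,8-trihydroxy-10-phenyldeca-1,9-dien-1-yl]-5,6-dihydro-2H-pyran-2-one | O=C1C=CC[C@H](/C=C/C[C@H](O)C[C@@H](O)C[C@@H](O)/C=C/c2ccccc2)O1 | target

**Step count**

Total steps: 16. Longest linear sequence: 11 steps (steps 1, 3–10, 15, 16, from (S)-glycidyl tosylate); the lactone branch is steps 11–14 and the aldehyde is step 2.

**Steps most likely to fail**

Step 3 (Prins cyclisation). The electron-withdrawing tosyloxymethyl group may slow ionisation of the hemiacetal. Aldehyde self-condensation, loss of benzyl alcohol from the aldehyde, or 2-oxonia-Cope exchange (erosion of optical purity, scrambled side chains) could then compete. The fallback generates the same oxocarbenium ion without free aldehyde or water, by a segment-coupling Prins sequence that sets out from 3 and 5. Oxidation of 5 (NaClO2, NaH2PO4, 2-methylbut-2-ene, t-BuOH/H2O) gives 3-(benzyloxy)propanoic acid F1. Esterification of F1 with 3 (DCC, DMAP, CH2Cl2) gives (2S)-1-(tosyloxy)pent-4-en-2-yl 3-(benzyloxy)propanoate F2. Reduction with i-Bu2AlH at −78 °C and trapping of the aluminium hemiacetal in the same flask with Ac2O, pyridine and DMAP gives the α-acetoxy ether F3. Treatment of F3 with CF3CO2H in CH2Cl2 ionises the acetate, the cation cyclises through the same chair to 6, and methanolysis returns to the route at 7.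

Step 7 (styryl addition). Facial selectivity may be poor, because the ring oxygen β to the aldehyde can chelate zinc and favour the 11,13-anti isomer, or because uncatalysed background addition competes. The fallback sets C13 by reagent-controlled ketone reduction and sets out from 10. Addition of 13 without ligand (or use of the unselective mixture itself) gives the C13-epimeric allylic alcohols F4. Oxidation with MnO2 in CH2Cl2 gives the (E)-enone F5. Corey–Bakshi–Shibata reduction with (S)-2-methyl-CBS-oxazaborolidine and BH3·SMe2 at −40 °C, with the styryl group acting as the large substituent, should give the 13R alcohol and returns to the route at 14.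

Step 15 (cross-metathesis). The hindered, electron-poor vinyl lactone may engage slowly, so that homodimerisation of 17 and attack of the ruthenium carbene on the styryl alkene (loss of the phenyl terminus) take over. The fallback builds the lactone on the chain and sets out from 17.
- Silylation of the C11 hydroxyl (TBSOTf, 2,6-lutidine) gives the tris-silyl ether F6.
- Cross-metathesis of F6 with excess acrolein, a small and fast partner (Hoveyda–Grubbs second-generation catalyst RuCl2(H2IMes)(=CH-C6H4-2-OiPr)), gives the (E)-enal F7.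
- Brown allylation with B-allyldiisopinocampheylborane made from (+)-Ipc2BOMe and allylmagnesium bromide (Re-face addition) gives the 5R homoallylic alcohol F8.
- Acylation with 22 and Et3N gives the acrylate F9.
- Ring-closing metathesis with the first-generation Grubbs catalyst RuCl2(PCy3)2(=CHPh), which leaves 1,2-disubstituted and styryl alkenes alone, gives the tris-silyl lactone F10.
- HF·pyridine then returns to the route at the target 26.

**Further compounds**

F1 | step 3 | 3-(benzyloxy)propanoic acid | OC(=O)CCOCc1ccccc1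
F2 | step 3 | (2S)-1-[(4-methylbenzenesulfonyl)oxy]pent-4-en-2-yl 3-(benzyloxy)propanoate | Cc1ccc(cc1)S(=O)(=O)OC[C@@H](OC(=O)CCOCc2ccccc2)CC=C
F3 | step 3 | 3-(benzyloxy)-1-{[(2S)-1-[(4-methylbenzenesulfonyl)oxy]pent-4-en-2-yl]oxy}propyl acetate (both acetal epimers) | Cc1ccc(cc1)S(=O)(=O)OC[C@@H](OC(CCOCc2ccccc2)OC(C)=O)CC=C
F4 | step 7 | [(2S,4R,6S)-4-[(tert-butyldimethylsilyl)oxy]-6-[(3E)-2-hydroxy-4-phenylbut-3-en-1-yl]oxan-2-yl]methyl 4-methylbenzenesulfonate (mixture of C13 epimers) | Cc1ccc(cc1)S(=O)(=O)OC[C@@H]1C[C@H](O[Si](C)(C)C(C)(C)C)C[C@H](CC(O)/C=C/c2ccccc2)O1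
F5 | step 7 | [(2S,4R,6R)-4-[(tert-butyldimethylsilyl)oxy]-6-[(3E)-2-oxo-4-phenylbut-3-en-1-yl]oxan-2-yl]methyl 4-methylbenzenesulfonate | Cc1ccc(cc1)S(=O)(=O)OC[C@@H]1C[C@H](O[Si](C)(C)C(C)(C)C)C[C@H](CC(=O)/C=C/c2ccccc2)O1
F6 | step 15 | (1E,3R,5R,7S)-3,5,7-tris[(tert-butyldimethylsilyl)oxy]-1-phenyldeca-1,9-diene | C=CC[C@H](O[Si](C)(C)C(C)(C)C)C[C@@H](O[Si](C)(C)C(C)(C)C)C[C@@H](O[Si](C)(C)C(C)(C)C)/C=C/c1ccccc1
F7 | step 15 | (2E,5S,7R,9R,10E)-5,7,9-tris[(tert-butyldimethylsilyl)oxy]-11-phenylundeca-2,10-dienal | O=C/C=C/C[C@H](O[Si](C)(C)C(C)(C)C)C[C@@H](O[Si](C)(C)C(C)(C)C)C[C@@H](O[Si](C)(C)C(C)(C)C)/C=C/c1ccccc1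
F8 | step 15 | (4R,5E,8S,10R,12R,13E)-8,10,12-tris[(tert-butyldimethylsilyl)oxy]-14-phenyltetradeca-1,5,13-trien-4-ol | C=CC[C@@H](O)/C=C/C[C@H](O[Si](C)(C)C(C)(C)C)C[C@@H](O[Si](C)(C)C(C)(C)C)C[C@@H](O[Si](C)(C)C(C)(C)C)/C=C/c1ccccc1
F9 | step 15 | (4R,5E,8S,10R,12R,13E)-8,10,12-tris[(tert-butyldimethylsilyl)oxy]-14-phenyltetradeca-1,5,13-trien-4-yl prop-2-enoate | C=CC[C@@H](OC(=O)C=C)/C=C/C[C@H](O[Si](C)(C)C(C)(C)C)C[C@@H](O[Si](C)(C)C(C)(C)C)C[C@@H](O[Si](C)(C)C(C)(C)C)/C=C/c1ccccc1
F10 | step 15 | (6R)-6-[(1E,4S,6R,8R,9E)-4,6,8-tris[(tert-butyldimethylsilyl)oxy]-10-phenyldeca-1,9-dien-1-yl]-5,6-dihydro-2H-pyran-2-one | O=C1C=CC[C@H](/C=C/C[C@H](O[Si](C)(C)C(C)(C)C)C[C@@H](O[Si](C)(C)C(C)(C)C)C[C@@H](O[Si](C)(C)C(C)(C)C)/C=C/c2ccccc2)O1
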